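**Plan**

1. Retrosynthesis: the C8 methacrylate, the C9 acetate and the C14 aldehyde oxygen come off first. The 10-membered carbocycle is then opened at C7–C8 to a C8 aldehyde and a 3-(bromomethyl)butenolide (C13–C11=C7). The butenolide is cut at C7=C11 (metathesis) and at the C6–O acyl bond, and the chain at C3–C4 (sp3–sp2 coupling), C1=C10 (Wittig) and C5–C6 (alkynylation).
2. Enabling feature: C8 is a carbinol carbon and its neighbour C7 is the γ-carbon of the C13–C11(=C7)–C12 unit of the α-methylene-γ-lactone (ring O–C6–C7–C11–C12). An allyl metal at C13 can therefore deliver C7 to a C8 aldehyde with allylic transposition, which makes the C7–C8 bond, the C11=C13 methylene, the C8 oxygen and the ring C1–C10 in one event.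
3. Forward order: east piece (C1–C3, C8–C10, C14; steps 1–6) and west piece (C4–C7, C15; steps 7–8) are joined at C3–C4 (step 9). The five-membered lactone ring is made by acylation and ring-closing metathesis (steps 10–11), the 10-membered ring is closed last (step 14), and the esters and the C14 aldehyde follow (steps 15–20).
4. Stereochemistry: C9 comes from the chiral pool (D-glyceric acid acetonide ester) and C6 from a catalytic enantioselective alkynylation. C7 is set from C6 in the ring closure (trans lactone). C8 is formed as the 8R alcohol under chair and Felkin–Anh control and inverted to 8S by the Mitsunobu esterification that installs the methacrylate.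
5. Olefin geometry: C1=C10 comes from the Z-selective Wittig reaction of an α-alkoxy ketone and is kept in the SeO2 oxidation of C14. C4=C5 comes from trans-hydroalumination/iodination and a stereoretentive coupling.

Key step: step 14

Remark: germacrane numbering is used for the skeleton (ring C1–C10, lactone O on C6, carbonyl C12, C11=C13, C14 on C10, C15 on C4); both ring double bonds are cis within the ring.
Remark: 4, 11, 20 and 27 are taken as purchased reagents.
Remark: the (R,R) ligand in step 7 is assumed to give the 3S alcohol by analogy with its facial preference in other aldehyde alkynylations; the antipodal ligand is used if a Mosher ester check shows the opposite sense.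

Step 1
Reactants: 1 methyl (R)-2,2-dimethyl-1,3-dioxolane-4-carboxylate
Product: 3 (R)-1-(2,2-dimethyl-1,3-dioxolan-4-yl)ethan-1-one, via Weinreb amide 2 (not isolated)
Conditions: MeNH(OMe)·HCl, i-PrMgCl, THF, −20 °C; then MeMgBr, −20 → 0 °C; aq. NH4Cl
Reagents that add atoms: methylmagnesium bromide, C[Mg]Br (N,O-dimethylhydroxylamine hydrochloride, CNOC.Cl, enters intermediate 2 only)
Why: The magnesium amide converts the ester into the Weinreb amide, whose chelated adduct with MeMgBr stops at the ketone (Weinreb ketone synthesis), and the C9 stereocentre is not touched.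

Step 2
Reactants: 3 (R)-1-(2,2-dimethyl-1,3-dioxolan-4-yl)ethan-1-one; 4 [3-(tert-butyldimethylsilyloxy)propyl]triphenylphosphonium bromide
Product: 6 (4S)-4-[(2Z)-5-(tert-butyldimethylsilyloxy)pent-2-en-2-yl]-2,2-dimethyl-1,3-dioxolane, via phosphorus ylide 5 (not isolated)
Conditions: 4, KN(SiMe3)2, THF, 0 °C; then 3, −78 °C → rt
Reagents that add atoms: none
Why: The Wittig reaction of an α-alkoxy methyl ketone with a non-stabilised ylide is Z-selective, placing the new chain (C2) cis to the oxygen-bearing C9 and the C14 methyl trans to it, and the low temperature should keep the enolisable C9 centre intact.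

Step 3
Reactants: 6 (4S)-4-[(2Z)-5-(tert-butyldimethylsilyloxy)pent-2-en-2-yl]-2,2-dimethyl-1,3-dioxolane
Product: 7 (3Z)-4-[(4S)-2,2-dimethyl-1,3-dioxolan-4-yl]pent-3-en-1-ol
Conditions: Bu4NF, THF, 0 °C → rt
Reagents that add atoms: none
Why: Fluoride cleaves the primary silyl ether while the acetonide and the olefin are inert.

Step 4
Reactants: 7 (3Z)-4-[(4S)-2,2-dimethyl-1,3-dioxolan-4-yl]pent-3-en-1-ol
Product: 8 (4S)-4-[(2Z)-5-iodopent-2-en-2-yl]-2,2-dimethyl-1,3-dioxolane
Conditions: I2, PPh3, imidazole, CH2Cl2, 0 °C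
Reagents that add atoms: iodine, II
Why: Appel-type iodination of the primary alcohol proceeds by SN2 displacement of the oxyphosphonium ion under buffered conditions that spare the acetonide.

Step 5
Reactants: 8 (4S)-4-[(2Z)-5-iodopent-2-en-2-yl]-2,2-dimethyl-1,3-dioxolane
Product: 9 (2S,3Z)-6-iodo-3-methylhex-3-ene-1,2-diol
Conditions: AcOH/H2O (4:1), 40 °C
Reagents that add atoms: none
Why: Mild acid hydrolysis of the terminal acetonide goes through the acetal carbon, so the allylic C9–O bond is not broken and the configuration is kept.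

Step 6
Reactants: 9 (2S,3Z)-6-iodo-3-methylhex-3-ene-1,2-diol
Product: 10 (2S,3Z)-6-iodo-3-methyl-1,2-bis(triethylsilyloxy)hex-3-ene
Conditions: Et3SiOTf, 2,6-lutidine, CH2Cl2, −78 → 0 °C
Reagents that add atoms: triethylsilyl trifluoromethanesulfonate, CC[Si](CC)(CC)OS(=O)(=O)C(F)(F)F
Why: The silyl triflate with a hindered base silylates both hydroxyls without N-alkylation by the primary iodide, giving a primary silyl ether (later C8 aldehyde) and a non-chelating secondary one (C9).

Step 7
Reactants: 11 tert-butyldiphenyl(prop-2-yn-1-yloxy)silane; 12 acrolein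
Product: 14 (3S)-6-(tert-butyldiphenylsilyloxy)hex-1-en-4-yn-3-ol, via alkynylzinc 13 (not isolated)
Conditions: 11, Me2Zn, (R,R)-ProPhenol (cat.), Ph3PO (cat.), toluene, 0 °C; then 12 added slowly, 0 °C; aq. NH4Cl
Reagents that add atoms: none
Why: Zinc–ProPhenol-catalysed enantioselective 1,2-addition of the alkynylzinc to an α,β-unsaturated aldehyde, in which the chiral dinuclear zinc catalyst differentiates the aldehyde faces and sets C6.

Step 8
Reactants: 14 (3S)-6-(tert-butyldiphenylsilyloxy)hex-1-en-4-yn-3-ol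
Product: 16 (3S,4Z)-6-(tert-butyldiphenylsilyloxy)-5-iodohexa-1,4-dien-3-ol, via alkenylaluminate 15 (not isolated)
Conditions: NaAlH2(OCH2CH2OMe)2, THF, 0 °C; then I2, −78 °C
Reagents that add atoms: iodine, II
Why: Hydroxyl-directed trans-hydroalumination of the propargylic alcohol delivers H to C5 and Al to C4 in a five-membered alkoxyaluminate, and iodinolysis with retention gives the vinyl iodide with iodine cis to C6.

Step 9
Reactants: 10 (2S,3Z)-6-iodo-3-methyl-1,2-bis(triethylsilyloxy)hex-3-ene; 16 (3S,4Z)-6-(tert-butyldiphenylsilyloxy)-5-iodohexa-1,4-dien-3-ol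
Product: 19 (3S,4E,8Z,10S)-5-[(tert-butyldiphenylsilyloxy)methyl]-9-methyl-10,11-bis(triethylsilyloxy)undeca-1,4,8-trien-3-ol, via alkyllithium 17 (not isolated), via borate 18 (not isolated)
Conditions: 10, t-BuLi, Et2O, −78 °C; B-methoxy-9-BBN, THF, −78 °C → rt; then 16, Pd(dppf)Cl2 (cat.), AsPh3 (cat.), Cs2CO3, DMF/H2O, rt
Reagents that add atoms: none
Why: Iodine–lithium exchange and capture by the borinate give a B-alkyl borate that couples with the vinyl iodide under zerovalent palladium catalysis with retention (B-alkyl Suzuki–Miyaura coupling), so C3 takes the place of iodine cis to C6 and the free C6 hydroxyl is tolerated.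

Step 10
Reactants: 19 (3S,4E,8Z,10S)-5-[(tert-butyldiphenylsilyloxy)methyl]-9-methyl-10,11-bis(triethylsilyloxy)undeca-1,4,8-trien-3-ol; 20 2-(bromomethyl)acrylic acid
Product: 21 (3S,4E,8Z,10S)-5-[(tert-butyldiphenylsilyloxy)methyl]-9-methyl-10,11-bis(triethylsilyloxy)undeca-1,4,8-trien-3-yl 2-(bromomethyl)prop-2-enoate
Conditions: DCC, DMAP (cat.), CH2Cl2, −20 → 0 °C
Reagents that add atoms: none
Why: Steglich esterification of the only free (secondary, bis-allylic) hydroxyl brings in C11, C12 and C13 with the allylic bromide, the low temperature limiting attack of the catalyst on the bromide.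

Step 11
Reactants: 21 (3S,4E,8Z,10S)-5-[(tert-butyldiphenylsilyloxy)methyl]-9-methyl-10,11-bis(triethylsilyloxy)undeca-1,4,8-trien-3-yl 2-(bromomethyl)prop-2-enoate
Product: 22 (5R)-3-(bromomethyl)-5-[(1E,5Z,7S)-2-[(tert-butyldiphenylsilyloxy)methyl]-6-methyl-7,8-bis(triethylsilyloxy)octa-1,5-dien-1-yl]furan-2(5H)-one
Conditions: second-generation Grubbs catalyst (cat.), CH2Cl2, 40 °C, dilute
Reagents that add atoms: none
Why: In this ring-closing metathesis the ruthenium carbene loads at the monosubstituted C7 vinyl group and closes onto the 1,1-disubstituted acrylate olefin to give the five-membered butenolide with loss of ethylene, the trisubstituted olefins being too hindered to compete.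

Step 12
Reactants: 22 (5R)-3-(bromomethyl)-5-[(1E,5Z,7S)-2-[(tert-butyldiphenylsilyloxy)methyl]-6-methyl-7,8-bis(triethylsilyloxy)octa-1,5-dien-1-yl]furan-2(5H)-one
Product: 23 (5R)-3-(bromomethyl)-5-[(1E,5Z,7S)-2-[(tert-butyldiphenylsilyloxy)methyl]-8-hydroxy-6-methyl-7-(triethylsilyloxy)octa-1,5-dien-1-yl]furan-2(5H)-one
Conditions: PPTS (cat.), MeOH/CH2Cl2, 0 °C
Reagents that add atoms: none
Why: Acid-catalysed methanolysis removes the primary triethylsilyl ether much faster than the hindered secondary one, while the tert-butyldiphenylsilyl ether and the allylic bromide are stable to this weakly acidic, non-nucleophilic medium.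

Step 13
Reactants: 23 (5R)-3-(bromomethyl)-5-[(1E,5Z,7S)-2-[(tert-butyldiphenylsilyloxy)methyl]-8-hydroxy-6-methyl-7-(triethylsilyloxy)octa-1,5-dien-1-yl]furan-2(5H)-one
Product: 24 (2S,3Z,7E)-8-[(2R)-4-(bromomethyl)-5-oxo-2,5-dihydrofuran-2-yl]-7-[(tert-butyldiphenylsilyloxy)methyl]-3-methyl-2-(triethylsilyloxy)octa-3,7-dienal
Conditions: Dess–Martin periodinane, CH2Cl2, 0 °C → rt; used at once
Reagents that add atoms: none
Why: Dess–Martin oxidation is base-free, so the α-silyloxy aldehyde should form without epimerisation at C9 and the allylic bromide is untouched.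

Step 14
Reactants: 24 (2S,3Z,7E)-8-[(2R)-4-(bromomethyl)-5-oxo-2,5-dihydrofuran-2-yl]-7-[(tert-butyldiphenylsilyloxy)methyl]-3-methyl-2-(triethylsilyloxy)octa-3,7-dienal
Product: 26 (1(10)Z,4E,6R,7R,8R,9S)-15-(tert-butyldiphenylsilyloxy)-8-hydroxy-9-(triethylsilyloxy)germacra-1(10),4,11(13)-trien-12,6-olide, via allylchromium species 25 (not isolated)
Conditions: CrCl2 (10 equiv), THF, rt; 24 added over 12 h by syringe pump (final 2 mM); aq. work-up
Reagents that add atoms: none
Why: Two equivalents of CrCl2 (divalent chromium) reduce the allylic C13–Br bond to an allylchromium species of trivalent chromium, which adds to the C8 aldehyde through a six-membered Zimmerman–Traxler transition state with allylic transposition, so that the γ-carbon C7 bonds to C8 and the C11=C13 methylene appears; the closest known reaction types are the intramolecular Nozaki–Hiyama–Kishi/Barbier allylation used to close 10-membered germacranolide rings and the intermolecular addition of 5-substituted 3-(bromomethyl)furan-2(5H)-ones to aldehydes. The only ring closed is the 10-membered carbocycle, by 10-exo-trig attack on the aldehyde carbonyl, the lactone ring being already in place. C7 is controlled by C6: chromium and aldehyde occupy the butenolide face opposite the C6–C5 bond, which gives the trans-fused lactone (H6 and H7 anti), because closure on the other face would eclipse the tether across C6–C7. C8 is controlled by the fixed geometry of the ring-bound allyl unit (C6 trans to C13, an E-crotyl-type reagent) in a chair with C9 equatorial, which gives the C6/O8-anti adduct, and by Felkin–Anh addition anti to the non-chelating C9 silyloxy group; both elements point to the 8R alcohol, the C8 epimer of the target, which step 15 inverts (C7 has the target's spatial arrangement and reads R in 26 only because of CIP priorities). The step needs γ- over α-attack of the allyl unit (secured by the closed transition state), ring closure over oligomerisation (high dilution, slow addition, two cis-trisubstituted olefins as turn elements in the seven-atom tether) and a single electrophile (lactone and silyl ethers are inert to allylchromium).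

Step 15
Reactants: 26 (1(10)Z,4E,6R,7R,8R,9S)-15-(tert-butyldiphenylsilyloxy)-8-hydroxy-9-(triethylsilyloxy)germacra-1(10),4,11(13)-trien-12,6-olide; 27 methacrylic acid
Product: 28 (1(10)Z,4E,6R,7S,8S,9S)-15-(tert-butyldiphenylsilyloxy)-8-(methacryloyloxy)-9-(triethylsilyloxy)germacra-1(10),4,11(13)-trien-12,6-olide
Conditions: PPh3, DIAD, toluene, 0 °C → rt
Reagents that add atoms: none
Why: In this Mitsunobu esterification the C8 oxyphosphonium ion is displaced by methacrylate in an SN2 process with inversion (8R to 8S), installing the ester with the target configuration, while the silyl ether at C9 excludes neighbouring-group participation (the C7 descriptor changes to S through CIP priorities only).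

Step 16
Reactants: 28 (1(10)Z,4E,6R,7S,8S,9S)-15-(tert-butyldiphenylsilyloxy)-8-(methacryloyloxy)-9-(triethylsilyloxy)germacra-1(10),4,11(13)-trien-12,6-olide
Product: 29 (1(10)Z,4E,6R,7S,8S,9S)-15-(tert-butyldiphenylsilyloxy)-9-hydroxy-8-(methacryloyloxy)germacra-1(10),4,11(13)-trien-12,6-olide
Conditions: HF·pyridine, pyridine, THF, 0 °C
Reagents that add atoms: none
Why: Fluoride cleaves the secondary triethylsilyl ether much faster than the primary tert-butyldiphenylsilyl ether at 0 °C, and the buffered medium should leave both esters in place.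

Step 17
Reactants: 29 (1(10)Z,4E,6R,7S,8S,9S)-15-(tert-butyldiphenylsilyloxy)-9-hydroxy-8-(methacryloyloxy)germacra-1(10),4,11(13)-trien-12,6-olide
Product: 30 (1(10)Z,4E,6R,7S,8S,9S)-9-acetoxy-15-(tert-butyldiphenylsilyloxy)-8-(methacryloyloxy)germacra-1(10),4,11(13)-trien-12,6-olide
Conditions: Ac2O, pyridine, DMAP (cat.), CH2Cl2, 0 °C
Reagents that add atoms: acetic anhydride, CC(=O)OC(C)=O
Why: Acylation of the only free hydroxyl (C9), run directly after step 16 to forestall acyl migration from O8.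

Step 18
Reactants: 30 (1(10)Z,4E,6R,7S,8S,9S)-9-acetoxy-15-(tert-butyldiphenylsilyloxy)-8-(methacryloyloxy)germacra-1(10),4,11(13)-trien-12,6-olide
Product: 31 (1(10)Z,4E,6R,7S,8S,9S)-9-acetoxy-15-(tert-butyldiphenylsilyloxy)-14-hydroxy-8-(methacryloyloxy)germacra-1(10),4,11(13)-trien-12,6-olide
Conditions: SeO2 (0.5 equiv), t-BuOOH, CH2Cl2, rt
Reagents that add atoms: selenium dioxide, O=[Se]=O (oxygen donor, turned over by tert-butyl hydroperoxide, CC(C)(C)OO)
Why: Riley allylic oxidation (ene reaction, then [2,3]-sigmatropic shift) attacks the more substituted end of the C1=C10 olefin at the methyl group trans to C2 and returns the double bond with C14 trans to C2, a reaction type known for the C14 methyl of germacranolides; the C4=C5 olefin carries two allylic C–O bonds and the two acrylate olefins are electron-poor, so they should react more slowly.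

Step 19
Reactants: 31 (1(10)Z,4E,6R,7S,8S,9S)-9-acetoxy-15-(tert-butyldiphenylsilyloxy)-14-hydroxy-8-(methacryloyloxy)germacra-1(10),4,11(13)-trien-12,6-olide
Product: 32 (1(10)E,4E,6R,7S,8S,9S)-9-acetoxy-15-(tert-butyldiphenylsilyloxy)-8-(methacryloyloxy)-14-oxogermacra-1(10),4,11(13)-trien-12,6-olide
Conditions: MnO2, CH2Cl2, rt
Reagents that add atoms: none
Why: Manganese dioxide oxidises the only free, primary allylic alcohol to the enal without touching esters or olefin geometry (the descriptor changes to E through CIP priorities only).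

Step 20
Reactants: 32 (1(10)E,4E,6R,7S,8S,9S)-9-acetoxy-15-(tert-butyldiphenylsilyloxy)-8-(methacryloyloxy)-14-oxogermacra-1(10),4,11(13)-trien-12,6-olide
Product: 33 (1(10)E,4E,6R,7S,8S,9S)-9-acetoxy-15-hydroxy-8-(methacryloyloxy)-14-oxogermacra-1(10),4,11(13)-trien-12,6-olide
Conditions: HF·pyridine, THF, 0 °C → rt
Reagents that add atoms: none
Why: Fluoride removes the primary allylic silyl ether under near-neutral conditions that should spare the enal, the acetate, the methacrylate and the α-methylene lactone.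

**Compound list**

1 | methyl (R)-2,2-dimethyl-1,3-dioxolane-4-carboxylate | COC(=O)[C@@H]1OC(C)(C)OC1 | starting material
2 | (R)-N-methoxy-N,2,2-trimethyl-1,3-dioxolane-4-carboxamide (Weinreb amide, not isolated) | CON(C)C(=O)[C@@H]1OC(C)(C)OC1 | intermediate
3 | (R)-1-(2,2-dimethyl-1,3-dioxolan-4-yl)ethan-1-one | CC(=O)[C@@H]1OC(C)(C)OC1 | intermediate
4 | [3-(tert-butyldimethylsilyloxy)propyl]triphenylphosphonium bromide | CC(C)(C)[Si](C)(C)OCCC[P+](c1ccccc1)(c1ccccc1)c1ccccc1.[Br-] | starting material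
5 | [3-(tert-butyldimethylsilyloxy)propylidene]triphenylphosphorane (ylide, not isolated) | CC(C)(C)[Si](C)(C)OCCC=P(c1ccccc1)(c1ccccc1)c1ccccc1 | intermediate
6 | (4S)-4-[(2Z)-5-(tert-butyldimethylsilyloxy)pent-2-en-2-yl]-2,2-dimethyl-1,3-dioxolane | CC(C)(C)[Si](C)(C)OCC/C=C(/C)[C@@H]1OC(C)(C)OC1 | intermediate
7 | (3Z)-4-[(4S)-2,2-dimethyl-1,3-dioxolan-4-yl]pent-3-en-1-ol | OCC/C=C(/C)[C@@H]1OC(C)(C)OC1 | intermediate
8 | (4S)-4-[(2Z)-5-iodopent-2-en-2-yl]-2,2-dimethyl-1,3-dioxolane | ICC/C=C(/C)[C@@H]1OC(C)(C)OC1 | intermediate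
9 | (2S,3Z)-6-iodo-3-methylhex-3-ene-1,2-diol | ICC/C=C(/C)[C@@H](CO)O | intermediate
10 | (2S,3Z)-6-iodo-3-methyl-1,2-bis(triethylsilyloxy)hex-3-ene | ICC/C=C(/C)[C@@H](CO[Si](CC)(CC)CC)O[Si](CC)(CC)CC | intermediate
11 | tert-butyldiphenyl(prop-2-yn-1-yloxy)silane | C#CCO[Si](c1ccccc1)(c1ccccc1)C(C)(C)C | starting material
12 | acrolein | C=CC=O | starting material
13 | methyl[3-(tert-butyldiphenylsilyloxy)prop-1-yn-1-yl]zinc (not isolated) | C[Zn]C#CCO[Si](c1ccccc1)(c1ccccc1)C(C)(C)C | intermediate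
14 | (3S)-6-(tert-butyldiphenylsilyloxy)hex-1-en-4-yn-3-ol | O[C@@H](C=C)C#CCO[Si](c1ccccc1)(c1ccccc1)C(C)(C)C | intermediate
15 | cyclic sodium alkenyl(alkoxy)aluminate of 14, Al on C4 and on the C6 oxygen (not isolated) | C=C[C@@H]1O[Al-](OCCOC)(OCCOC)C(CO[Si](c2ccccc2)(c2ccccc2)C(C)(C)C)=C1.[Na+] | intermediate
16 | (3S,4Z)-6-(tert-butyldiphenylsilyloxy)-5-iodohexa-1,4-dien-3-ol | O[C@@H](C=C)/C=C(/CO[Si](c1ccccc1)(c1ccccc1)C(C)(C)C)I | intermediate
17 | [(3Z,5S)-4-methyl-5,6-bis(triethylsilyloxy)hex-3-en-1-yl]lithium (not isolated) | [Li]CC/C=C(/C)[C@@H](CO[Si](CC)(CC)CC)O[Si](CC)(CC)CC | intermediate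
18 | lithium B-methoxy-B-[(3Z,5S)-4-methyl-5,6-bis(triethylsilyloxy)hex-3-en-1-yl]-9-borabicyclo[3.3.1]nonan-9-uide (not isolated) | CO[B-]1(CC/C=C(/C)[C@@H](CO[Si](CC)(CC)CC)O[Si](CC)(CC)CC)C2CCCC1CCC2.[Li+] | intermediate
19 | (3S,4E,8Z,10S)-5-[(tert-butyldiphenylsilyloxy)methyl]-9-methyl-10,11-bis(triethylsilyloxy)undeca-1,4,8-trien-3-ol | O[C@@H](C=C)/C=C(/CO[Si](c1ccccc1)(c1ccccc1)C(C)(C)C)CC/C=C(/C)[C@@H](CO[Si](CC)(CC)CC)O[Si](CC)(CC)CC | intermediate
20 | 2-(bromomethyl)acrylic acid | C=C(CBr)C(=O)O | starting material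
21 | (3S,4E,8Z,10S)-5-[(tert-butyldiphenylsilyloxy)methyl]-9-methyl-10,11-bis(triethylsilyloxy)undeca-1,4,8-trien-3-yl 2-(bromomethyl)prop-2-enoate | C=C(CBr)C(=O)O[C@@H](C=C)/C=C(/CO[Si](c1ccccc1)(c1ccccc1)C(C)(C)C)CC/C=C(/C)[C@@H](CO[Si](CC)(CC)CC)O[Si](CC)(CC)CC | intermediate
22 | (5R)-3-(bromomethyl)-5-[(1E,5Z,7S)-2-[(tert-butyldiphenylsilyloxy)methyl]-6-methyl-7,8-bis(triethylsilyloxy)octa-1,5-dien-1-yl]furan-2(5H)-one | O=C1O[C@@H](C=C1CBr)/C=C(/CO[Si](c2ccccc2)(c2ccccc2)C(C)(C)C)CC/C=C(/C)[C@@H](CO[Si](CC)(CC)CC)O[Si](CC)(CC)CC | intermediate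
23 | (5R)-3-(bromomethyl)-5-[(1E,5Z,7S)-2-[(tert-butyldiphenylsilyloxy)methyl]-8-hydroxy-6-methyl-7-(triethylsilyloxy)octa-1,5-dien-1-yl]furan-2(5H)-one | O=C1O[C@@H](C=C1CBr)/C=C(/CO[Si](c2ccccc2)(c2ccccc2)C(C)(C)C)CC/C=C(/C)[C@@H](CO)O[Si](CC)(CC)CC | intermediate
24 | (2S,3Z,7E)-8-[(2R)-4-(bromomethyl)-5-oxo-2,5-dihydrofuran-2-yl]-7-[(tert-butyldiphenylsilyloxy)methyl]-3-methyl-2-(triethylsilyloxy)octa-3,7-dienal | O=C1O[C@@H](C=C1CBr)/C=C(/CO[Si](c2ccccc2)(c2ccccc2)C(C)(C)C)CC/C=C(/C)[C@@H](C=O)O[Si](CC)(CC)CC | intermediate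
25 | allylchromium dichloride derived from 24, CrCl2 unit on C13 (not isolated) | O=C1O[C@@H](C=C1C[Cr](Cl)Cl)/C=C(/CO[Si](c2ccccc2)(c2ccccc2)C(C)(C)C)CC/C=C(/C)[C@@H](C=O)O[Si](CC)(CC)CC | intermediate
26 | (1(10)Z,4E,6R,7R,8R,9S)-15-(tert-butyldiphenylsilyloxy)-8-hydroxy-9-(triethylsilyloxy)germacra-1(10),4,11(13)-trien-12,6-olide | O[C@@H]1[C@H]2C(=C)C(=O)O[C@@H]2/C=C(/CO[Si](c3ccccc3)(c3ccccc3)C(C)(C)C)CC/C=C(/C)[C@@H]1O[Si](CC)(CC)CC | intermediate
27 | methacrylic acid | C=C(C)C(=O)O | starting material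
28 | (1(10)Z,4E,6R,7S,8S,9S)-15-(tert-butyldiphenylsilyloxy)-8-(methacryloyloxy)-9-(triethylsilyloxy)germacra-1(10),4,11(13)-trien-12,6-olide | C=C(C)C(=O)O[C@H]1[C@H]2C(=C)C(=O)O[C@@H]2/C=C(/CO[Si](c3ccccc3)(c3ccccc3)C(C)(C)C)CC/C=C(/C)[C@@H]1O[Si](CC)(CC)CC | intermediate
29 | (1(10)Z,4E,6R,7S,8S,9S)-15-(tert-butyldiphenylsilyloxy)-9-hydroxy-8-(methacryloyloxy)germacra-1(10),4,11(13)-trien-12,6-olide | C=C(C)C(=O)O[C@H]1[C@H]2C(=C)C(=O)O[C@@H]2/C=C(/CO[Si](c3ccccc3)(c3ccccc3)C(C)(C)C)CC/C=C(/C)[C@@H]1O | intermediate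
30 | (1(10)Z,4E,6R,7S,8S,9S)-9-acetoxy-15-(tert-butyldiphenylsilyloxy)-8-(methacryloyloxy)germacra-1(10),4,11(13)-trien-12,6-olide | C=C(C)C(=O)O[C@H]1[C@H]2C(=C)C(=O)O[C@@H]2/C=C(/CO[Si](c3ccccc3)(c3ccccc3)C(C)(C)C)CC/C=C(/C)[C@@H]1OC(C)=O | intermediate
31 | (1(10)Z,4E,6R,7S,8S,9S)-9-acetoxy-15-(tert-butyldiphenylsilyloxy)-14-hydroxy-8-(methacryloyloxy)germacra-1(10),4,11(13)-trien-12,6-olide | C=C(C)C(=O)O[C@H]1[C@H]2C(=C)C(=O)O[C@@H]2/C=C(/CO[Si](c3ccccc3)(c3ccccc3)C(C)(C)C)CC/C=C(/CO)[C@@H]1OC(C)=O | intermediate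
32 | (1(10)E,4E,6R,7S,8S,9S)-9-acetoxy-15-(tert-butyldiphenylsilyloxy)-8-(methacryloyloxy)-14-oxogermacra-1(10),4,11(13)-trien-12,6-olide | C=C(C)C(=O)O[C@H]1[C@H]2C(=C)C(=O)O[C@@H]2/C=C(/CO[Si](c3ccccc3)(c3ccccc3)C(C)(C)C)CC/C=C(/C=O)[C@@H]1OC(C)=O | intermediate
33 | (1(10)E,4E,6R,7S,8S,9S)-9-acetoxy-15-hydroxy-8-(methacryloyloxy)-14-oxogermacra-1(10),4,11(13)-trien-12,6-olide | C=C(C)C(=O)O[C@H]1[C@H]2C(=C)C(=O)O[C@@H]2/C=C(/CO)CC/C=C(/C=O)[C@@H]1OC(C)=O | target

**Count and risks**

Total step count: 20. Longest linear sequence: 18 steps (steps 1–6, then 9–20).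

Steps most likely to fail:

1. Step 14. Oligomerisation or simple reduction of the allylic bromide may outrun the 10-membered ring closure, or the closure may show poor facial control. The fallback sets out from 16 and 10 and comes back at 26; it forms C7–C8 between two pieces and closes the ring at C3–C4 instead. Vinyl iodide 16 is esterified with 20 (DCC) to the iodo dienyl acrylate F1, which second-generation Grubbs catalyst should close to the iodoalkenyl bromobutenolide F2. Iodide 10 is desilylated at the primary oxygen (PPTS, MeOH) to the primary alcohol F3 and oxidised (Dess–Martin periodinane) to the iodo aldehyde F4. A Barbier allylation of F4 with F2 (indium metal, THF/H2O) should give the open-chain homoallylic alcohol F5 with the same trans-lactone and 8R sense. Zinc insertion into the primary iodide (Zn dust, LiCl, THF) and intramolecular Negishi coupling with the vinyl iodide (Pd(PPh3)4, high dilution) would then close the ring to 26.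

2. Step 15. Elimination of the activated C8 oxygen, or esterification without inversion at this hindered ring carbon, may prevail. The fallback sets out from 26 and comes back at 28. Oxidation of 26 (Dess–Martin periodinane) gives the 8-ketone F6. Luche reduction (NaBH4, CeCl3·7H2O, MeOH, −78 °C) from the open face of the ketone, away from the lactone ring, should give the 8S alcohol F7. Acylation with methacrylic anhydride (DMAP, Et3N, CH2Cl2) leads to 28. This detour also converges any 8R/8S mixture from step 14.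

3. Step 18. Site selectivity may be lost (ene reaction at the C4=C5 olefin) or the polyfunctional macrocycle may be over-oxidised. The fallback sets out from 30 and comes back at 31. The C14 methyl of 30 is hydroxylated enzymatically by an engineered cytochrome P450 monooxygenase (a P450 BM3 variant, whole cells or lysate with NADPH regeneration, aqueous buffer/DMSO, rt), an enzyme class used for allylic methyl hydroxylation of germacranolides. No new compound is made.

**Further compounds**

F1 | step 14 | (3S,4Z)-6-(tert-butyldiphenylsilyloxy)-5-iodohexa-1,4-dien-3-yl 2-(bromomethyl)prop-2-enoate | C=C(CBr)C(=O)O[C@@H](C=C)/C=C(/CO[Si](c1ccccc1)(c1ccccc1)C(C)(C)C)I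
F2 | step 14 | (5S)-3-(bromomethyl)-5-[(1Z)-3-(tert-butyldiphenylsilyloxy)-2-iodoprop-1-en-1-yl]furan-2(5H)-one | O=C1O[C@@H](C=C1CBr)/C=C(/CO[Si](c2ccccc2)(c2ccccc2)C(C)(C)C)I
F3 | step 14 | (2S,3Z)-6-iodo-3-methyl-2-(triethylsilyloxy)hex-3-en-1-ol | ICC/C=C(/C)[C@@H](CO)O[Si](CC)(CC)CC
F4 | step 14 | (2S,3Z)-6-iodo-3-methyl-2-(triethylsilyloxy)hex-3-enal | ICC/C=C(/C)[C@@H](C=O)O[Si](CC)(CC)CC
F5 | step 14 | (4R,5S)-4-[(1R,2S,3Z)-1-hydroxy-6-iodo-3-methyl-2-(triethylsilyloxy)hex-3-en-1-yl]-5-[(1Z)-3-(tert-butyldiphenylsilyloxy)-2-iodoprop-1-en-1-yl]-3-methylidenedihydrofuran-2(3H)-one | O[C@H]([C@H]1C(=C)C(=O)O[C@@H]1/C=C(/CO[Si](c2ccccc2)(c2ccccc2)C(C)(C)C)I)[C@@H](O[Si](CC)(CC)CC)/C(C)=C\CCI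
F6 | step 15 | (1(10)Z,4E,6R,7S,9S)-15-(tert-butyldiphenylsilyloxy)-8-oxo-9-(triethylsilyloxy)germacra-1(10),4,11(13)-trien-12,6-olide | O=C1[C@H]2C(=C)C(=O)O[C@@H]2/C=C(/CO[Si](c3ccccc3)(c3ccccc3)C(C)(C)C)CC/C=C(/C)[C@@H]1O[Si](CC)(CC)CC
F7 | step 15 | (1(10)Z,4E,6R,7R,8S,9S)-15-(tert-butyldiphenylsilyloxy)-8-hydroxy-9-(triethylsilyloxy)germacra-1(10),4,11(13)-trien-12,6-olide | O[C@H]1[C@H]2C(=C)C(=O)O[C@@H]2/C=C(/CO[Si](c3ccccc3)(c3ccccc3)C(C)(C)C)CC/C=C(/C)[C@@H]1O[Si](CC)(CC)CC
F0 | step 18 | none | none
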